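**Retrosynthetic overview**

1. Numbering follows the plakortolides (C1 lactone carbonyl, C3 and C6 peroxide carbons, C16 benzylic). The strategy rests on the 1,2-dioxane ring (O–O, C3, C4, C5, C6): C4 and C5 lie across the ring from the O–O bond, so a temporary C4=C5 alkene lets the ring be closed at carbon and then lets the C1 carboxyl put the lactone oxygen on C4 cis to C2.
2. Late disconnections: C10=C11 (Julia–Kocienski olefination with a C11–C16 sulfone from styrene and hex-5-en-1-ol) and lactone O–C4 (iodolactonisation, then tin hydride removes iodine from C5).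
3. Key disconnection: C4=C5 by ring-closing metathesis of an acyclic bis-allylic dialkyl peroxide carrying the C5 vinyl group on C6 and the C4 isopropenyl group on C3.
4. Peroxide assembly: C6–OOH by perhydrolysis (inversion) of a Sharpless epoxide; O–C3 by amine-catalysed conjugate addition of that hydroperoxide to 4-methylpenta-2,4-dienal; only after the O–O bond is fully alkylated is the glycol left by the epoxide cleaved and methylenated to the C5 vinyl group. The C5–C10 chain comes from a Stille coupling of prenol- and but-2-yn-1-ol-derived halves.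
5. Ring order: 3,6-dihydro-1,2-dioxine first (step 12), cis-fused γ-lactone second (step 14).

Key step: step 12

Assumption: the C10 oxygen is carried as a TBDPS ether so that it outlasts the acidic perhydrolysis, and C1 passes through the metathesis as the primary alcohol (reduced in the flask in step 9, re-oxidised in step 13) because a β-peroxy aldehyde would not survive the ylide of step 11; C5′ denotes the carbon later cleaved from C5.

**Route**

Step 1
Reactants: 1 3-methylbut-2-en-1-ol (prenol)
Product: 2 tert-butyl[(3-methylbut-2-en-1-yl)oxy]diphenylsilane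
Conditions: TBDPSCl, imidazole, CH2Cl2, 0 °C → rt
Reagents that add atoms: tert-butyl(chloro)diphenylsilane, CC(C)(C)[Si](Cl)(c1ccccc1)c1ccccc1
Why: Imidazole-promoted O-silylation of a primary alcohol, with the TBDPS group chosen to survive the acid-catalysed perhydrolysis of step 7.

Step 2
Reactants: 2 tert-butyl[(3-methylbut-2-en-1-yl)oxy]diphenylsilane
Product: 3 (2E)-4-[(tert-butyldiphenylsilyl)oxy]-2-methylbut-2-en-1-ol
Conditions: SeO2 (20 mol%), t-BuOOH, salicylic acid (cat.), CH2Cl2, rt
Reagents that add atoms: tert-butyl hydroperoxide, CC(C)(C)OO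
Why: Selenium dioxide allylic oxidation (ene reaction then [2,3]-sigmatropic shift) hydroxylates the methyl group trans to the CH2O chain of the trisubstituted alkene, which fixes the 8E geometry.

Step 3
Reactants: 3 (2E)-4-[(tert-butyldiphenylsilyl)oxy]-2-methylbut-2-en-1-ol
Product: 4 {[(2E)-4-bromo-3-methylbut-2-en-1-yl]oxy}(tert-butyl)diphenylsilane
Conditions: CBr4, PPh3, CH2Cl2, 0 °C
Reagents that add atoms: tetrabromomethane, BrC(Br)(Br)Br
Why: Appel bromination displaces the activated primary allylic oxygen by SN2 without allylic transposition or loss of alkene geometry.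

Step 4
Reactants: 5 but-2-yn-1-ol
Product: 7 (2Z)-3-(tributylstannyl)but-2-en-1-ol, via sodium vinylalanate 6 (not isolated)
Conditions: Red-Al (1.05 equiv), THF, 0 °C → rt; then Bu3SnOTf, −78 °C → rt
Reagents that add atoms: tributyltin trifluoromethanesulfonate, CCCC[Sn](CCCC)(CCCC)OS(=O)(=O)C(F)(F)F
Why: Alkoxide-directed trans-hydroalumination of the propargylic alcohol places aluminium on C3 cis to the CH2O group in a five-membered alanate, and aluminium-to-tin exchange with retention should give the Z-vinylstannane.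

Step 5
Reactants: 4 {[(2E)-4-bromo-3-methylbut-2-en-1-yl]oxy}(tert-butyl)diphenylsilane; 7 (2Z)-3-(tributylstannyl)but-2-en-1-ol
Product: 8 (2Z,5E)-7-[(tert-butyldiphenylsilyl)oxy]-3,5-dimethylhepta-2,5-dien-1-ol
Conditions: Pd2(dba)3 (2.5 mol%), AsPh3 (10 mol%), THF, 50 °C
Reagents that add atoms: none
Why: Stille coupling of a vinylstannane with an allylic bromide joins C6 to C7 at the unsubstituted allyl terminus with retention of both alkene geometries and tolerates the free hydroxyl.

Step 6
Reactants: 8 (2Z,5E)-7-[(tert-butyldiphenylsilyl)oxy]-3,5-dimethylhepta-2,5-dien-1-ol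
Product: 9 [(2R,3S)-3-{(2E)-4-[(tert-butyldiphenylsilyl)oxy]-2-methylbut-2-en-1-yl}-3-methyloxiran-2-yl]methanol
Conditions: Ti(OiPr)4 (10 mol%), D-(−)-DIPT (12 mol%), t-BuOOH, 4 Å MS, CH2Cl2, −20 °C
Reagents that add atoms: tert-butyl hydroperoxide, CC(C)(C)OO
Why: Sharpless asymmetric epoxidation, in which the D-(−)-tartrate complex delivers oxygen to the face of the Z-allylic alcohol that gives the (2R,3S)-epoxide (C6 still S here), while the silylated C8=C9 alkene has no free hydroxyl to bind titanium.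

Step 7
Reactants: 9 [(2R,3S)-3-{(2E)-4-[(tert-butyldiphenylsilyl)oxy]-2-methylbut-2-en-1-yl}-3-methyloxiran-2-yl]methanol
Product: 10 (2R,3R,5E)-7-[(tert-butyldiphenylsilyl)oxy]-3-hydroperoxy-3,5-dimethylhept-5-ene-1,2-diol
Conditions: H2O2 (anhydrous, in Et2O, 10 equiv), H3PMo12O40 (3 mol%), Et2O, rt
Reagents that add atoms: hydrogen peroxide, OO
Why: Acid-catalysed epoxide perhydrolysis, in which H2O2 attacks the activated oxirane at the tertiary carbon C6 anti to the departing oxygen, so inversion sets the 6R configuration of the target and leaves a vicinal diol as the latent vinyl group.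

Step 8
Reactants: 11 methacrolein (2-methylprop-2-enal); 12 (triphenylphosphoranylidene)acetaldehyde
Product: 13 (2E)-4-methylpenta-2,4-dienal
Conditions: methacrolein (2 equiv), toluene, 80 °C
Reagents that add atoms: none
Why: Wittig olefination with a stabilised ylide gives the E-enal, and methacrolein in excess should outcompete the less electrophilic dienal product for the ylide.

Step 9
Reactants: 10 (2R,3R,5E)-7-[(tert-butyldiphenylsilyl)oxy]-3-hydroperoxy-3,5-dimethylhept-5-ene-1,2-diol; 13 (2E)-4-methylpenta-2,4-dienal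
Product: 15 (2R,3R,5E)-7-[(tert-butyldiphenylsilyl)oxy]-3-{[(3S)-5-hydroxy-2-methylpent-1-en-3-yl]peroxy}-3,5-dimethylhept-5-ene-1,2-diol, via β-peroxy aldehyde 14 (not isolated)
Conditions: 13 (2 equiv), (S)-α,α-diphenylprolinol trimethylsilyl ether (20 mol%), PhCO2H (20 mol%), toluene, 0 °C; then MeOH, NaBH4, 0 °C
Reagents that add atoms: none
Why: Iminium-catalysed asymmetric conjugate addition of a hydroperoxide to an enal (β-peroxidation), in which the (S)-catalyst shields the face of the s-trans E-iminium ion syn to its bulky group so the α-effect nucleophile should add to the Si face of C3 and set 3S under catalyst control, the acid co-catalyst protonates the enamine before it can displace the tertiary alkoxide to an epoxide, and borohydride removes the aldehyde before retro-addition.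

Step 10
Reactants: 15 (2R,3R,5E)-7-[(tert-butyldiphenylsilyl)oxy]-3-{[(3S)-5-hydroxy-2-methylpent-1-en-3-yl]peroxy}-3,5-dimethylhept-5-ene-1,2-diol
Product: 16 (2R,4E)-6-[(tert-butyldiphenylsilyl)oxy]-2-{[(3S)-5-hydroxy-2-methylpent-1-en-3-yl]peroxy}-2,4-dimethylhex-4-enal
Conditions: NaIO4, THF/H2O (3:1), 0 °C → rt
Reagents that add atoms: none
Why: Periodate glycol cleavage removes C5′ and leaves a non-enolisable α-peroxy aldehyde, the dialkyl peroxide (unlike the earlier hydroperoxide) being stable next to a carbonyl group.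

Step 11
Reactants: 16 (2R,4E)-6-[(tert-butyldiphenylsilyl)oxy]-2-{[(3S)-5-hydroxy-2-methylpent-1-en-3-yl]peroxy}-2,4-dimethylhex-4-enal
Product: 17 (3S)-3-{[(3R,5E)-7-[(tert-butyldiphenylsilyl)oxy]-3,5-dimethylhepta-1,5-dien-3-yl]peroxy}-4-methylpent-4-en-1-ol
Conditions: Ph3PCH3Br (3.5 equiv), KHMDS (3.3 equiv), THF, 0 °C; then 16, −78 → 0 °C
Reagents that add atoms: methyltriphenylphosphonium bromide, C[P+](c1ccccc1)(c1ccccc1)c1ccccc1.[Br-]
Why: Wittig methylenation of a hindered aldehyde that has no α-hydrogen, the dialkyl peroxide having no β-carbonyl group at this stage and so tolerating the ylide at low temperature, with the extra equivalent covering the free hydroxyl.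

Step 12
Reactants: 17 (3S)-3-{[(3R,5E)-7-[(tert-butyldiphenylsilyl)oxy]-3,5-dimethylhepta-1,5-dien-3-yl]peroxy}-4-methylpent-4-en-1-ol
Product: 18 2-[(3S,6R)-6-{(2E)-4-[(tert-butyldiphenylsilyl)oxy]-2-methylbut-2-en-1-yl}-4,6-dimethyl-3,6-dihydro-1,2-dioxin-3-yl]ethan-1-ol
Conditions: Grubbs second-generation catalyst (10 mol%), CH2Cl2 (0.005 M), 40 °C
Reagents that add atoms: none
Why: Ring-closing olefin metathesis: the ruthenium alkylidene loads on the monosubstituted C5 vinyl group, adds across the 1,1-disubstituted C4 isopropenyl alkene through a ruthenacyclobutane and releases ethylene, the closest known reaction being the closure of dienyl dialkyl peroxides to 3,6-dihydro-1,2-dioxines. The six-membered ring closes by forming the C4=C5 bond between two alkene carbons held in place by the C6–O–O–C3 chain, giving an endocyclic trisubstituted alkene. No stereocentre is formed or touched, and C3 and C6 enter with their configurations fixed. The step needs chemoselectivity among three alkenes and tolerance of the O–O bond: only the vinyl and isopropenyl groups have the right substitution and spacing, whereas the trisubstituted C8=C9 allylic ether is hindered and could only close a four- or seven-membered ring. Dialkyl peroxides, unlike hydroperoxides, do not oxidise the ruthenium carbene, which is why the O–O bond is fully alkylated before this step, and high dilution with loss of ethylene should drive the closure.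

Step 13
Reactants: 18 2-[(3S,6R)-6-{(2E)-4-[(tert-butyldiphenylsilyl)oxy]-2-methylbut-2-en-1-yl}-4,6-dimethyl-3,6-dihydro-1,2-dioxin-3-yl]ethan-1-ol
Product: 20 [(3S,6R)-6-{(2E)-4-[(tert-butyldiphenylsilyl)oxy]-2-methylbut-2-en-1-yl}-4,6-dimethyl-3,6-dihydro-1,2-dioxin-3-yl]acetic acid, via dioxine aldehyde 19 (not isolated)
Conditions: TEMPO (20 mol%), PhI(OAc)2 (2.5 equiv), MeCN/H2O (1:1), rt
Reagents that add atoms: water, O
Why: Nitroxyl-catalysed oxidation with a hypervalent iodine co-oxidant takes the primary alcohol through the aldehyde hydrate to the acid under weakly acidic conditions, which avoids base-induced β-elimination of the C3 peroxide.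

Step 14
Reactants: 20 [(3S,6R)-6-{(2E)-4-[(tert-butyldiphenylsilyl)oxy]-2-methylbut-2-en-1-yl}-4,6-dimethyl-3,6-dihydro-1,2-dioxin-3-yl]acetic acid
Product: 21 (3R,4S,4aR,7aS)-3-{(2E)-4-[(tert-butyldiphenylsilyl)oxy]-2-methylbut-2-en-1-yl}-4-iodo-3,4a-dimethyl-3,4,4a,7a-tetrahydrofuro[3,2-c][1,2]dioxin-6(7H)-one (iodine on C5 trans to the lactone oxygen)
Conditions: I2 (1.5 equiv), NaHCO3 (sat. aq.), CH2Cl2, 0 °C, dark
Reagents that add atoms: iodine, II
Why: Iodolactonisation, in which the carboxylate opens the iodonium ion of the C4=C5 alkene in 5-exo fashion at the more substituted carbon C4, and because the two-carbon tether from C3 can reach only the face of C4 on which C2 lies, the γ-lactone is cis-fused and the C4 configuration of the target is set with iodine anti on C5.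

Step 15
Reactants: 21 the iodolactone
Product: 22 (3R,4aS,7aS)-3-{(2E)-4-[(tert-butyldiphenylsilyl)oxy]-2-methylbut-2-en-1-yl}-3,4a-dimethyl-3,4,4a,7a-tetrahydrofuro[3,2-c][1,2]dioxin-6(7H)-one
Conditions: Bu3SnH (1.5 equiv), Et3B (20 mol%), air, toluene, 0 °C → rt
Reagents that add atoms: none
Why: Radical-chain dehalogenation with tin hydride, in which the C5 radical is held by the six-membered ring gauche to the O–O bond and so cannot reach the geometry for attack on oxygen before it takes hydrogen from the stannane.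

Step 16
Reactants: 22 the silyl ether lactone
Product: 23 (3R,4aS,7aS)-3-[(2E)-4-hydroxy-2-methylbut-2-en-1-yl]-3,4a-dimethyl-3,4,4a,7a-tetrahydrofuro[3,2-c][1,2]dioxin-6(7H)-one
Conditions: HF·pyridine, pyridine, THF, 0 °C → rt
Reagents that add atoms: none
Why: Fluoride-mediated desilylation under weakly acidic conditions, which spares the β-peroxy lactone that a basic fluoride source could open.

Step 17
Reactants: 23 the allylic alcohol
Product: 24 (2E)-4-[(3R,4aS,7aS)-3,4a-dimethyl-6-oxohexahydrofuro[3,2-c][1,2]dioxin-3-yl]-3-methylbut-2-enal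
Conditions: MnO2 (20 equiv), CH2Cl2, rt
Reagents that add atoms: none
Why: Manganese dioxide oxidation is selective for the allylic alcohol and should give the E-enal without touching the peroxide or the lactone.

Step 18
Reactants: 25 styrene; 26 hex-5-en-1-ol
Product: 27 (5E)-6-phenylhex-5-en-1-ol
Conditions: styrene (3 equiv), Grubbs second-generation catalyst (2 mol%), CH2Cl2, 40 °C
Reagents that add atoms: none
Why: Olefin cross-metathesis between a terminal alkene and excess styrene gives the thermodynamically favoured E-styrenyl alkene (15E).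

Step 19
Reactants: 27 (5E)-6-phenylhex-5-en-1-ol
Product: 28 1-phenyl-5-{[(5E)-6-phenylhex-5-en-1-yl]sulfanyl}-1H-tetrazole
Conditions: 1-phenyl-1H-tetrazole-5-thiol, PPh3, DIAD, THF, 0 °C → rt
Reagents that add atoms: 1-phenyl-1H-tetrazole-5-thiol, Sc1nnnn1-c1ccccc1
Why: Mitsunobu reaction, in which the acidic tetrazole thiol displaces the activated primary alcohol by SN2.

Step 20
Reactants: 28 the sulfide
Product: 29 1-phenyl-5-{[(5E)-6-phenylhex-5-en-1-yl]sulfonyl}-1H-tetrazole
Conditions: (NH4)6Mo7O24·4H2O (10 mol%), 30% H2O2 (5 equiv), EtOH, 0 °C → rt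
Reagents that add atoms: hydrogen peroxide, OO
Why: Molybdate-catalysed sulfide-to-sulfone oxidation with hydrogen peroxide, which is chemoselective over the styrenyl alkene.

Step 21
Reactants: 24 the enal; 29 the sulfone
Product: 30 plakortolide H
Conditions: 29 (1.3 equiv), KHMDS (1.25 equiv), DME, −78 °C, 30 min; then 24, −78 °C → rt
Reagents that add atoms: none
Why: Julia–Kocienski olefination, in which the preformed potassium sulfonyl carbanion adds to the enal and Smiles rearrangement with loss of sulfur dioxide and tetrazolate should give the 10E alkene (the usual outcome for phenyltetrazolyl sulfones with KHMDS in DME), while premetalation keeps free base away from the β-peroxy lactone.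

**Compound list**

1 | 3-methylbut-2-en-1-ol (prenol) | CC(C)=CCO | starting material
2 | tert-butyl[(3-methylbut-2-en-1-yl)oxy]diphenylsilane | CC(C)=CCO[Si](c1ccccc1)(c1ccccc1)C(C)(C)C | intermediate
3 | (2E)-4-[(tert-butyldiphenylsilyl)oxy]-2-methylbut-2-en-1-ol | OC/C(C)=C/CO[Si](c1ccccc1)(c1ccccc1)C(C)(C)C | intermediate
4 | {[(2E)-4-bromo-3-methylbut-2-en-1-yl]oxy}(tert-butyl)diphenylsilane | BrC/C(C)=C/CO[Si](c1ccccc1)(c1ccccc1)C(C)(C)C | intermediate
5 | but-2-yn-1-ol | CC#CCO | starting material
6 | sodium vinylalanate (sodium 2,2-bis(2-methoxyethoxy)-3-methyl-2,5-dihydro-1,2-oxaaluminol-2-uide) | CC1=CCO[Al-]1(OCCOC)OCCOC.[Na+] | intermediate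
7 | (2Z)-3-(tributylstannyl)but-2-en-1-ol | C/C(=C/CO)[Sn](CCCC)(CCCC)CCCC | intermediate
8 | (2Z,5E)-7-[(tert-butyldiphenylsilyl)oxy]-3,5-dimethylhepta-2,5-dien-1-ol | OC/C=C(/C)C/C(C)=C/CO[Si](c1ccccc1)(c1ccccc1)C(C)(C)C | intermediate
9 | [(2R,3S)-3-{(2E)-4-[(tert-butyldiphenylsilyl)oxy]-2-methylbut-2-en-1-yl}-3-methyloxiran-2-yl]methanol | OC[C@H]1O[C@@]1(C)C/C(C)=C/CO[Si](c1ccccc1)(c1ccccc1)C(C)(C)C | intermediate
10 | (2R,3R,5E)-7-[(tert-butyldiphenylsilyl)oxy]-3-hydroperoxy-3,5-dimethylhept-5-ene-1,2-diol | OC[C@@H](O)[C@@](C)(C/C(C)=C/CO[Si](c1ccccc1)(c1ccccc1)C(C)(C)C)OO | intermediate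
11 | methacrolein (2-methylprop-2-enal) | C=C(C)C=O | starting material
12 | (triphenylphosphoranylidene)acetaldehyde | O=CC=P(c1ccccc1)(c1ccccc1)c1ccccc1 | starting material
13 | (2E)-4-methylpenta-2,4-dienal | C=C(C)/C=C/C=O | intermediate
14 | (3S)-3-{[(2R,3R,5E)-7-[(tert-butyldiphenylsilyl)oxy]-1,2-dihydroxy-3,5-dimethylhept-5-en-3-yl]peroxy}-4-methylpent-4-enal | OC[C@@H](O)[C@@](C)(C/C(C)=C/CO[Si](c1ccccc1)(c1ccccc1)C(C)(C)C)OO[C@@H](CC=O)C(C)=C | intermediate
15 | (2R,3R,5E)-7-[(tert-butyldiphenylsilyl)oxy]-3-{[(3S)-5-hydroxy-2-methylpent-1-en-3-yl]peroxy}-3,5-dimethylhept-5-ene-1,2-diol | OC[C@@H](O)[C@@](C)(C/C(C)=C/CO[Si](c1ccccc1)(c1ccccc1)C(C)(C)C)OO[C@@H](CCO)C(C)=C | intermediate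
16 | (2R,4E)-6-[(tert-butyldiphenylsilyl)oxy]-2-{[(3S)-5-hydroxy-2-methylpent-1-en-3-yl]peroxy}-2,4-dimethylhex-4-enal | O=C[C@@](C)(C/C(C)=C/CO[Si](c1ccccc1)(c1ccccc1)C(C)(C)C)OO[C@@H](CCO)C(C)=C | intermediate
17 | (3S)-3-{[(3R,5E)-7-[(tert-butyldiphenylsilyl)oxy]-3,5-dimethylhepta-1,5-dien-3-yl]peroxy}-4-methylpent-4-en-1-ol (metathesis precursor) | C=C[C@@](C)(C/C(C)=C/CO[Si](c1ccccc1)(c1ccccc1)C(C)(C)C)OO[C@@H](CCO)C(C)=C | intermediate
18 | 2-[(3S,6R)-6-{(2E)-4-[(tert-butyldiphenylsilyl)oxy]-2-methylbut-2-en-1-yl}-4,6-dimethyl-3,6-dihydro-1,2-dioxin-3-yl]ethan-1-ol (metathesis product) | OCC[C@@H]1OO[C@](C)(C/C(C)=C/CO[Si](c1ccccc1)(c1ccccc1)C(C)(C)C)C=C1C | intermediate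
19 | [(3S,6R)-6-{(2E)-4-[(tert-butyldiphenylsilyl)oxy]-2-methylbut-2-en-1-yl}-4,6-dimethyl-3,6-dihydro-1,2-dioxin-3-yl]acetaldehyde | O=CC[C@@H]1OO[C@](C)(C/C(C)=C/CO[Si](c1ccccc1)(c1ccccc1)C(C)(C)C)C=C1C | intermediate
20 | [(3S,6R)-6-{(2E)-4-[(tert-butyldiphenylsilyl)oxy]-2-methylbut-2-en-1-yl}-4,6-dimethyl-3,6-dihydro-1,2-dioxin-3-yl]acetic acid | OC(=O)C[C@@H]1OO[C@](C)(C/C(C)=C/CO[Si](c1ccccc1)(c1ccccc1)C(C)(C)C)C=C1C | intermediate
21 | (3R,4S,4aR,7aS)-3-{(2E)-4-[(tert-butyldiphenylsilyl)oxy]-2-methylbut-2-en-1-yl}-4-iodo-3,4a-dimethyl-3,4,4a,7a-tetrahydrofuro[3,2-c][1,2]dioxin-6(7H)-one | CC(C)(C)[Si](c1ccccc1)(c1ccccc1)OC/C=C(\C)C[C@]1(C)[C@@H](I)[C@]2(C)OC(=O)C[C@@H]2OO1 | intermediate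
22 | (3R,4aS,7aS)-3-{(2E)-4-[(tert-butyldiphenylsilyl)oxy]-2-methylbut-2-en-1-yl}-3,4a-dimethyl-3,4,4a,7a-tetrahydrofuro[3,2-c][1,2]dioxin-6(7H)-one | CC(C)(C)[Si](c1ccccc1)(c1ccccc1)OC/C=C(\C)C[C@]1(C)C[C@]2(C)OC(=O)C[C@@H]2OO1 | intermediate
23 | (3R,4aS,7aS)-3-[(2E)-4-hydroxy-2-methylbut-2-en-1-yl]-3,4a-dimethyl-3,4,4a,7a-tetrahydrofuro[3,2-c][1,2]dioxin-6(7H)-one | OC/C=C(\C)C[C@]1(C)C[C@]2(C)OC(=O)C[C@@H]2OO1 | intermediate
24 | (2E)-4-[(3R,4aS,7aS)-3,4a-dimethyl-6-oxohexahydrofuro[3,2-c][1,2]dioxin-3-yl]-3-methylbut-2-enal | O=C/C=C(\C)C[C@]1(C)C[C@]2(C)OC(=O)C[C@@H]2OO1 | intermediate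
25 | styrene | C=Cc1ccccc1 | starting material
26 | hex-5-en-1-ol | C=CCCCCO | starting material
27 | (5E)-6-phenylhex-5-en-1-ol | OCCCC/C=C/c1ccccc1 | intermediate
28 | 1-phenyl-5-{[(5E)-6-phenylhex-5-en-1-yl]sulfanyl}-1H-tetrazole | c1ccccc1/C=C/CCCCSc1nnnn1-c1ccccc1 | intermediate
29 | 1-phenyl-5-{[(5E)-6-phenylhex-5-en-1-yl]sulfonyl}-1H-tetrazole | O=S(=O)(CCCC/C=C/c1ccccc1)c1nnnn1-c1ccccc1 | intermediate
30 | plakortolide H, (3R,4aS,7aS)-3,4a-dimethyl-3-[(2E,4E,9E)-2-methyl-10-phenyldeca-2,4,9-trien-1-yl]-3,4,4a,7a-tetrahydrofuro[3,2-c][1,2]dioxin-6(7H)-one | C/C(=C\C=C\CCC/C=C/c1ccccc1)C[C@]1(C)C[C@]2(C)OC(=O)C[C@@H]2OO1 | target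

**Step count**

Total: 21 steps. Longest linear sequence: 16 steps (steps 1–3, 5–7, 9–17, 21).

**Steps most likely to fail**

Step 9 (conjugate addition of the hydroperoxide). The hydroperoxide may add at the δ-carbon of the dienal instead of the β-carbon. The enamine may collapse onto the O–O bond to give the epoxy aldehyde. The neighbouring hydroxy-hydroperoxide may acetalise the enal, or the chiral amine may give weak facial control with so bulky a tertiary hydroperoxide. The fallback sets out from 13 and 10 and returns at 15; it makes the O–C3 bond by Lewis-acid opening of an enantioenriched oxetane instead of by conjugate addition. Dienal 13 would be reduced (NaBH4, CeCl3·7H2O, MeOH, 0 °C) to (2E)-4-methylpenta-2,4-dien-1-ol F1. Sharpless epoxidation with L-(+)-DIPT would give [(2S,3S)-3-(prop-1-en-2-yl)oxiran-2-yl]methanol F2, and Red-Al (THF, 0 °C) would open it at C2 to (3R)-4-methylpent-4-ene-1,3-diol F3. Tosylation of the primary hydroxyl (TsCl, pyridine, 0 °C) would give (3R)-3-hydroxy-4-methylpent-4-en-1-yl 4-methylbenzenesulfonate F4, and KOtBu in THF would close (2R)-2-(prop-1-en-2-yl)oxetane F5. Hydroperoxide 10 would then open F5 at the allylic carbon with inversion (TMSOTf cat., Et2O, −78 → 0 °C), which should give 15 with the 3S configuration set by the oxetane and not by a catalyst.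

Step 12 (ring-closing metathesis). The carbene may load only slowly at the vinyl group next to the quaternary C6, so that catalyst decay, oligomerisation or thermal loss of the peroxide outruns the closure. The fallback sets out from 16 and returns at 18; it is a relay ring-closing metathesis that moves the loading site to a remote unhindered alkene. Aldehyde 16 would be olefinated with the ylide from hex-5-en-1-yltriphenylphosphonium bromide (NaHMDS, THF, −78 °C) to give the relay triene (3S)-3-{[(6Z,8R,10E)-12-[(tert-butyldiphenylsilyl)oxy]-8,10-dimethyldodeca-1,6,10-trien-8-yl]peroxy}-4-methylpent-4-en-1-ol F6. The catalyst would load on the terminal alkene of F6, close a five-membered carbocycle that is expelled, and so place the alkylidene on C5, which should then close onto the isopropenyl group to give 18.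

Step 21 (Julia–Kocienski olefination). E-selectivity at C10=C11 may erode with the conjugated aldehyde, or the carbanion may deprotonate C2 and trigger β-elimination of the peroxide from the lactone. The fallback sets out from 27 and 24 and returns at 30; it replaces kinetic E-control by a Z-selective Wittig reaction followed by thermodynamic isomerisation. Alcohol 27 would be converted (CBr4, PPh3, CH2Cl2) into [(1E)-6-bromohex-1-en-1-yl]benzene F7 and then (PPh3, MeCN, 80 °C) into triphenyl[(5E)-6-phenylhex-5-en-1-yl]phosphonium bromide F8. Its ylide (NaHMDS, THF, −78 °C), which is less basic than the sulfonyl carbanion, would olefinate 24 to the (10Z)-isomer of plakortolide H F9. Catalytic iodine (5 mol%, CH2Cl2, visible light, rt) should then equilibrate the disubstituted C10=C11 bond of the diene to the favoured E geometry and give 30.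

Further compounds
F1 | step 9 | (2E)-4-methylpenta-2,4-dien-1-ol | OC/C=C/C(C)=C
F2 | step 9 | [(2S,3S)-3-(prop-1-en-2-yl)oxiran-2-yl]methanol | OC[C@@H]1O[C@H]1C(C)=C
F3 | step 9 | (3R)-4-methylpent-4-ene-1,3-diol | O[C@H](CCO)C(C)=C
F4 | step 9 | (3R)-3-hydroxy-4-methylpent-4-en-1-yl 4-methylbenzenesulfonate | C=C(C)[C@H](O)CCOS(=O)(=O)c1ccc(C)cc1
F5 | step 9 | (2R)-2-(prop-1-en-2-yl)oxetane | C=C(C)[C@H]1CCO1
F6 | step 12 | (3S)-3-{[(6Z,8R,10E)-12-[(tert-butyldiphenylsilyl)oxy]-8,10-dimethyldodeca-1,6,10-trien-8-yl]peroxy}-4-methylpent-4-en-1-ol | C=CCCC/C=C\[C@@](C)(C/C(C)=C/CO[Si](c1ccccc1)(c1ccccc1)C(C)(C)C)OO[C@@H](CCO)C(C)=C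
F7 | step 21 | [(1E)-6-bromohex-1-en-1-yl]benzene | BrCCCC/C=C/c1ccccc1
F8 | step 21 | triphenyl[(5E)-6-phenylhex-5-en-1-yl]phosphonium bromide | [Br-].c1ccccc1/C=C/CCCC[P+](c1ccccc1)(c1ccccc1)c1ccccc1
F9 | step 21 | (10Z)-isomer of plakortolide H | C/C(=C\C=C/CCC/C=C/c1ccccc1)C[C@]1(C)C[C@]2(C)OC(=O)C[C@@H]2OO1
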